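**Retrosynthetic overview**

1. Feature: in 27 the Z alkene C2''=C3'' holds C1'' (on C8 of ring A) and the carbinol carbon C4'' on the same side, next to the C7 oxygen. O7–C7–C8–C1''–C2''=C3''–C4'' can therefore be tied into one seven-membered ring, in which only this geometry is possible.
2. Disconnections on the flavanone: C2–C1' (enantioselective conjugate arylation of chromone 20 with boronic acid 25), O1–C2 and C2–C3 (enaminone closure of ring C from ketone 17), and C4–C4a (aryllithium from bromide 12 plus an acetyl donor).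
3. The Z-hydroxyprenyl chain and O7–H come from hydride opening of benzoxepinone 10, and 10 comes from ring-closing metathesis of allyl methacrylate 9 (bond C2''=C3'').
4. 9 comes from 4-bromoresorcinol 1. The bromine blocks one ortho site, so a Claisen rearrangement places the allyl group on the future C8 without a regiochemical choice.
5. Ring order: ring A is bought; the temporary seven-membered lactone is closed in step 7 and opened in step 8; ring C is closed in step 12; ring B is attached in step 15.

Key step: step 7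

Assumption: the (R)-pyridine-oxazoline ligand is taken to give 2S, because the (S)-ligand gives (R)-β-aryl ketones from cyclic enones and the same face of a chromone maps onto 2R. If the sense proves opposite, the antipodal ligand is used.

**Route**

Step 1
Reactants: 1 4-bromoresorcinol
Product: 2 4-bromo-3-hydroxyphenyl 4-methylbenzenesulfonate
Conditions: TsCl (1.0 equiv), K2CO3, acetone, reflux
Reagents that add atoms: p-toluenesulfonyl chloride, Cc1ccc(cc1)S(=O)(=O)Cl
Why: Phenol O-sulfonylation under carbonate conditions should take the C1 hydroxyl, which has two free ortho positions and gives the more nucleophilic phenoxide, whereas the C3 hydroxyl is shielded by, and hydrogen-bonded to, the neighbouring bromine.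

Step 2
Reactants: 2 4-bromo-3-hydroxyphenyl 4-methylbenzenesulfonate; 3 allyl bromide
Product: 4 3-(allyloxy)-4-bromophenyl 4-methylbenzenesulfonate
Conditions: K2CO3, DMF, rt → 50 °C
Reagents that add atoms: none
Why: Williamson ether synthesis: carbonate deprotonates the remaining acidic ortho-bromophenol, the phenoxide is alkylated by the reactive allylic bromide, and the aryl sulfonate is inert under these conditions.

Step 3
Reactants: 4 3-(allyloxy)-4-bromophenyl 4-methylbenzenesulfonate
Product: 5 2-allyl-4-bromo-3-hydroxyphenyl 4-methylbenzenesulfonate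
Conditions: 1,2-dichlorobenzene, 185 °C (sealed tube)
Reagents that add atoms: none
Why: Aromatic Claisen rearrangement ([3,3]-sigmatropic shift, then tautomerisation): one of the two ortho carbons of the allyl ether carries bromine and cannot rearomatise by proton loss, so the allyl group should end on the carbon between the two oxygens, a terminus also favoured by the electron-withdrawing sulfonate meta to the ether.

Step 4
Reactants: 5 2-allyl-4-bromo-3-hydroxyphenyl 4-methylbenzenesulfonate
Product: 6 2-allyl-4-bromo-3-(methoxymethoxy)phenyl 4-methylbenzenesulfonate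
Conditions: MOMCl, i-Pr2NEt, CH2Cl2, 0 °C → rt
Reagents that add atoms: chloromethyl methyl ether, COCCl
Why: O-alkylation of a phenol with the small, highly reactive chloromethyl ether works even when the phenol has two ortho substituents, and the MOM group later stabilises the neighbouring aryllithium.

Step 5
Reactants: 6 2-allyl-4-bromo-3-(methoxymethoxy)phenyl 4-methylbenzenesulfonate
Product: 7 2-allyl-4-bromo-3-(methoxymethoxy)phenol
Conditions: KOH (2.5 equiv), MeOH–THF, 60 °C; AcOH to neutrality
Reagents that add atoms: none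
Why: Saponification of an aryl sulfonate: hydroxide attacks sulfur and expels the phenoxide, while the MOM acetal, the aryl bromide and, at this moderate temperature, the allyl group are stable to base.

Step 6
Reactants: 7 2-allyl-4-bromo-3-(methoxymethoxy)phenol; 8 methacryloyl chloride
Product: 9 2-allyl-4-bromo-3-(methoxymethoxy)phenyl methacrylate
Conditions: Et3N, DMAP (cat.), CH2Cl2, 0 °C
Reagents that add atoms: none
Why: O-acylation of a phenol with an acid chloride and a tertiary amine is fast at 0 °C, where the methacrylate does not polymerise and no other group reacts.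

Step 7
Reactants: 9 2-allyl-4-bromo-3-(methoxymethoxy)phenyl methacrylate
Product: 10 7-bromo-6-(methoxymethoxy)-3-methyl-1-benzoxepin-2(5H)-one
Conditions: (H2IMes)(PCy3)Cl2Ru=CHPh (second-generation Grubbs catalyst, 5 mol %), 1,4-benzoquinone (10 mol %), toluene (0.005 M), 80 °C, argon sparge
Reagents that add atoms: none
Why: The benzylidene catalyst exchanges first with the unhindered allyl terminus, the resulting ruthenium alkylidene at C2'' adds across the tethered methacrylate C=CH2 to give a ruthenacyclobutane, and cycloreversion forms C2''=C3'' while the two terminal CH2 groups leave as ethylene. The closest known reaction type is ring-closing metathesis of allyl-bearing methacrylates to α-methyl-α,β-unsaturated lactones with N-heterocyclic-carbene ruthenium catalysts. The one new ring, the seven-membered oxepinone O7–C7–C8–C1''–C2''–C3''–C4'', closes in this intramolecular cycloaddition–cycloreversion, and the ortho relation of the two arms on ring A keeps both alkenes within reach. No stereocentre is created; the selectivity needed is alkene geometry, and it is fixed by ring size, since a seven-membered ring can hold the double bond only with C1'' and C4'' on the same side, which is the Z geometry of 27. High dilution and removal of ethylene favour closure over intermolecular metathesis, and 1,4-benzoquinone traps ruthenium hydrides that would otherwise move the allyl double bond into conjugation with ring A. The aryl bromide, the MOM acetal and the aryl ester do not react with the catalyst.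

Step 8
Reactants: 10 7-bromo-6-(methoxymethoxy)-3-methyl-1-benzoxepin-2(5H)-one
Product: 11 4-bromo-2-[(2Z)-4-hydroxy-3-methylbut-2-en-1-yl]-3-(methoxymethoxy)phenol
Conditions: i-Bu2AlH (4 equiv), CH2Cl2, −78 → −20 °C; aq potassium sodium tartrate
Reagents that add atoms: none
Why: Reductive opening of an aryl ester with i-Bu2AlH: the first hydride gives a hemiacetal aluminate that expels the phenoxide and the Z-enal so formed is reduced at once in 1,2-fashion, so O7–H and the C4'' alcohol appear with the ring-derived Z geometry intact while C–Br and the MOM acetal are untouched at low temperature.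

Step 9
Reactants: 11 4-bromo-2-[(2Z)-4-hydroxy-3-methylbut-2-en-1-yl]-3-(methoxymethoxy)phenol
Product: 12 {4-bromo-3-(methoxymethoxy)-2-[(2Z)-3-methyl-4-(triisopropylsilyloxy)but-2-en-1-yl]phenoxy}triisopropylsilane
Conditions: TIPSCl (2.6 equiv), imidazole, DMAP (cat.), DMF, rt → 40 °C
Reagents that add atoms: chlorotriisopropylsilane, CC(C)[Si](Cl)(C(C)C)C(C)C
Why: Standard silylation with silyl chloride and imidazole caps both hydroxyls in one operation, and triisopropylsilyl is chosen because its aryl ether resists the basic amide acetal of step 12 and its alkyl ether resists the mild acid of steps 11 and 12.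

Step 10
Reactants: 12 {4-bromo-3-(methoxymethoxy)-2-[(2Z)-3-methyl-4-(triisopropylsilyloxy)but-2-en-1-yl]phenoxy}triisopropylsilane; 13 N-methoxy-N-methylacetamide
Product: 16 1-{2-(methoxymethoxy)-3-[(2Z)-3-methyl-4-(triisopropylsilyloxy)but-2-en-1-yl]-4-(triisopropylsilyloxy)phenyl}ethanone, via aryllithium 14 (not isolated), via lithium hemiaminal adduct 15 (not isolated)
Conditions: n-BuLi (1.05 equiv), THF, −78 °C; 13, −78 → 0 °C; AcOH (1.2 equiv)
Reagents that add atoms: none
Why: Bromine–lithium exchange at −78 °C outruns deprotonation of the benzylic-allylic CH2, the aryllithium is stabilised by the ortho MOM oxygen and has no ortho silyloxy group that could migrate, and acylation with a Weinreb amide stops at the ketone because the chelated tetrahedral adduct survives until the quench.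

Step 11
Reactants: 16 1-{2-(methoxymethoxy)-3-[(2Z)-3-methyl-4-(triisopropylsilyloxy)but-2-en-1-yl]-4-(triisopropylsilyloxy)phenyl}ethanone
Product: 17 1-{2-hydroxy-3-[(2Z)-3-methyl-4-(triisopropylsilyloxy)but-2-en-1-yl]-4-(triisopropylsilyloxy)phenyl}ethanone
Conditions: Bi(OTf)3 (2 mol %), THF–H2O (1:1), rt
Reagents that add atoms: none
Why: Lewis-acid-catalysed hydrolysis of a phenolic MOM acetal: the acetal ortho to the acetyl group is the most acid-labile function present, because the departing phenol is a good leaving group that ends hydrogen-bonded to the ketone, whereas the bulky triisopropylsilyl ethers should survive the short exposure.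

Step 12
Reactants: 17 1-{2-hydroxy-3-[(2Z)-3-methyl-4-(triisopropylsilyloxy)but-2-en-1-yl]-4-(triisopropylsilyloxy)phenyl}ethanone; 18 N,N-dimethylformamide dimethyl acetal
Product: 20 8-[(2Z)-3-methyl-4-(triisopropylsilyloxy)but-2-en-1-yl]-7-(triisopropylsilyloxy)-4H-chromen-4-one, via enaminone 19 (not isolated)
Conditions: 18 (3 equiv), toluene, 85 °C; concentrate; p-TsOH·H2O (1.2 equiv), CH2Cl2, rt
Reagents that add atoms: none
Why: Enaminone route to chromones: the amide acetal condenses with the methyl ketone, and protonation of the vinylogous amide lets the chelated phenol add to the β-carbon and expel dimethylamine (addition–elimination), which closes ring C while the liberated amine neutralises most of the acid.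

Step 13
Reactants: 21 4-bromocatechol
Product: 22 4-bromo-1,2-bis(tert-butyldimethylsilyloxy)benzene
Conditions: TBSCl (2.4 equiv), imidazole, DMF, rt
Reagents that add atoms: tert-butylchlorodimethylsilane, CC(C)(C)[Si](C)(C)Cl
Why: Standard bis-silylation of a catechol with silyl chloride and imidazole gives fluoride-labile protection that tolerates the lithiation that follows.

Step 14
Reactants: 22 4-bromo-1,2-bis(tert-butyldimethylsilyloxy)benzene
Product: 25 [3,4-bis(tert-butyldimethylsilyloxy)phenyl]boronic acid, via aryllithium 23 (not isolated), via lithium triisopropoxyborate 24 (not isolated)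
Conditions: n-BuLi, THF, −78 °C; B(Oi-Pr)3, −78 °C → rt; 1 M HCl to pH 5, 0 °C
Reagents that add atoms: triisopropyl borate, CC(C)OB(OC(C)C)OC(C)C; water, O
Why: Bromine–lithium exchange followed by borylation with a trialkyl borate and hydrolysis is the classical route to arylboronic acids, and the lithiated carbon has no ortho silyloxy group, so no silyl migration is expected.

Step 15
Reactants: 20 8-[(2Z)-3-methyl-4-(triisopropylsilyloxy)but-2-en-1-yl]-7-(triisopropylsilyloxy)-4H-chromen-4-one; 25 [3,4-bis(tert-butyldimethylsilyloxy)phenyl]boronic acid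
Product: 26 (2S)-2-[3,4-bis(tert-butyldimethylsilyloxy)phenyl]-8-[(2Z)-3-methyl-4-(triisopropylsilyloxy)but-2-en-1-yl]-7-(triisopropylsilyloxy)-2,3-dihydro-4H-chromen-4-one
Conditions: Pd(OCOCF3)2 (10 mol %), (R)-4-tert-butyl-2-(pyridin-2-yl)-4,5-dihydrooxazole (12 mol %), NH4PF6 (30 mol %), H2O (5 equiv), 25 (2 equiv), ClCH2CH2Cl, 60 °C
Reagents that add atoms: none
Why: Enantioselective palladium-catalysed conjugate addition of an arylboronic acid to a chromone: transmetalation gives a cationic aryl complex of divalent palladium bound to the pyridine-oxazoline, C2=C3 inserts through the face left open by the tert-butyl group of the ligand so that C2 is set as S, and protonolysis of the palladium enolate releases 26 without touching the hindered trisubstituted alkene.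

Step 16
Reactants: 26 (2S)-2-[3,4-bis(tert-butyldimethylsilyloxy)phenyl]-8-[(2Z)-3-methyl-4-(triisopropylsilyloxy)but-2-en-1-yl]-7-(triisopropylsilyloxy)-2,3-dihydro-4H-chromen-4-one
Product: 27 (2S)-2-(3,4-dihydroxyphenyl)-7-hydroxy-8-[(2Z)-4-hydroxy-3-methylbut-2-en-1-yl]-2,3-dihydro-4H-chromen-4-one
Conditions: HF·pyridine, pyridine, THF, 0 °C → rt; pH 6 phosphate buffer
Reagents that add atoms: none
Why: Fluoride-mediated desilylation under weakly acidic, pyridine-buffered conditions removes all four silyl groups, and because no phenoxide is generated the retro-oxa-Michael ring opening that would racemise C2 is avoided, as is acid-induced ionisation of the Z-allylic alcohol.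

**Compound list**

1 | 4-bromoresorcinol (4-bromobenzene-1,3-diol) | Oc1ccc(Br)c(O)c1 | starting material
2 | 4-bromo-3-hydroxyphenyl 4-methylbenzenesulfonate | Cc1ccc(cc1)S(=O)(=O)Oc1ccc(Br)c(O)c1 | intermediate
3 | allyl bromide | C=CCBr | starting material
4 | 3-(allyloxy)-4-bromophenyl 4-methylbenzenesulfonate | Cc1ccc(cc1)S(=O)(=O)Oc1ccc(Br)c(OCC=C)c1 | intermediate
5 | 2-allyl-4-bromo-3-hydroxyphenyl 4-methylbenzenesulfonate | Cc1ccc(cc1)S(=O)(=O)Oc1ccc(Br)c(O)c1CC=C | intermediate
6 | 2-allyl-4-bromo-3-(methoxymethoxy)phenyl 4-methylbenzenesulfonate | Cc1ccc(cc1)S(=O)(=O)Oc1ccc(Br)c(OCOC)c1CC=C | intermediate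
7 | 2-allyl-4-bromo-3-(methoxymethoxy)phenol | C=CCc1c(O)ccc(Br)c1OCOC | intermediate
8 | methacryloyl chloride | CC(=C)C(=O)Cl | starting material
9 | 2-allyl-4-bromo-3-(methoxymethoxy)phenyl methacrylate | C=CCc1c(OCOC)c(Br)ccc1OC(=O)C(C)=C | intermediate
10 | 7-bromo-6-(methoxymethoxy)-3-methyl-1-benzoxepin-2(5H)-one | CC1=CCc2c(OCOC)c(Br)ccc2OC1=O | intermediate
11 | 4-bromo-2-[(2Z)-4-hydroxy-3-methylbut-2-en-1-yl]-3-(methoxymethoxy)phenol | C/C(=C/Cc1c(O)ccc(Br)c1OCOC)CO | intermediate
12 | {4-bromo-3-(methoxymethoxy)-2-[(2Z)-3-methyl-4-(triisopropylsilyloxy)but-2-en-1-yl]phenoxy}triisopropylsilane | C/C(=C/Cc1c(O[Si](C(C)C)(C(C)C)C(C)C)ccc(Br)c1OCOC)CO[Si](C(C)C)(C(C)C)C(C)C | intermediate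
13 | N-methoxy-N-methylacetamide | CON(C)C(C)=O | starting material
14 | aryllithium from 12, lithium in place of bromine (not isolated) | C/C(=C/Cc1c(O[Si](C(C)C)(C(C)C)C(C)C)ccc([Li])c1OCOC)CO[Si](C(C)C)(C(C)C)C(C)C | intermediate
15 | lithium hemiaminal adduct of 14 and 13 (not isolated) | C/C(=C/Cc1c(O[Si](C(C)C)(C(C)C)C(C)C)ccc(C(C)(O[Li])N(C)OC)c1OCOC)CO[Si](C(C)C)(C(C)C)C(C)C | intermediate
16 | 1-{2-(methoxymethoxy)-3-[(2Z)-3-methyl-4-(triisopropylsilyloxy)but-2-en-1-yl]-4-(triisopropylsilyloxy)phenyl}ethanone | C/C(=C/Cc1c(O[Si](C(C)C)(C(C)C)C(C)C)ccc(C(C)=O)c1OCOC)CO[Si](C(C)C)(C(C)C)C(C)C | intermediate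
17 | 1-{2-hydroxy-3-[(2Z)-3-methyl-4-(triisopropylsilyloxy)but-2-en-1-yl]-4-(triisopropylsilyloxy)phenyl}ethanone | C/C(=C/Cc1c(O[Si](C(C)C)(C(C)C)C(C)C)ccc(C(C)=O)c1O)CO[Si](C(C)C)(C(C)C)C(C)C | intermediate
18 | N,N-dimethylformamide dimethyl acetal | COC(OC)N(C)C | starting material
19 | (2E)-3-(dimethylamino)-1-{2-hydroxy-3-[(2Z)-3-methyl-4-(triisopropylsilyloxy)but-2-en-1-yl]-4-(triisopropylsilyloxy)phenyl}prop-2-en-1-one (not isolated) | C/C(=C/Cc1c(O[Si](C(C)C)(C(C)C)C(C)C)ccc(C(=O)/C=C/N(C)C)c1O)CO[Si](C(C)C)(C(C)C)C(C)C | intermediate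
20 | 8-[(2Z)-3-methyl-4-(triisopropylsilyloxy)but-2-en-1-yl]-7-(triisopropylsilyloxy)-4H-chromen-4-one | C/C(=C/Cc1c(O[Si](C(C)C)(C(C)C)C(C)C)ccc2c1OC=CC2=O)CO[Si](C(C)C)(C(C)C)C(C)C | intermediate
21 | 4-bromocatechol (4-bromobenzene-1,2-diol) | Oc1ccc(Br)cc1O | starting material
22 | 4-bromo-1,2-bis(tert-butyldimethylsilyloxy)benzene | CC(C)(C)[Si](C)(C)Oc1ccc(Br)cc1O[Si](C)(C)C(C)(C)C | intermediate
23 | 3,4-bis(tert-butyldimethylsilyloxy)phenyllithium (not isolated) | CC(C)(C)[Si](C)(C)Oc1ccc([Li])cc1O[Si](C)(C)C(C)(C)C | intermediate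
24 | lithium [3,4-bis(tert-butyldimethylsilyloxy)phenyl]triisopropoxyborate (not isolated) | [Li+].CC(C)O[B-](OC(C)C)(OC(C)C)c1ccc(O[Si](C)(C)C(C)(C)C)c(O[Si](C)(C)C(C)(C)C)c1 | intermediate
25 | [3,4-bis(tert-butyldimethylsilyloxy)phenyl]boronic acid | CC(C)(C)[Si](C)(C)Oc1ccc(B(O)O)cc1O[Si](C)(C)C(C)(C)C | intermediate
26 | (2S)-2-[3,4-bis(tert-butyldimethylsilyloxy)phenyl]-8-[(2Z)-3-methyl-4-(triisopropylsilyloxy)but-2-en-1-yl]-7-(triisopropylsilyloxy)-2,3-dihydro-4H-chromen-4-one | C/C(=C/Cc1c(O[Si](C(C)C)(C(C)C)C(C)C)ccc2c1O[C@H](c1ccc(O[Si](C)(C)C(C)(C)C)c(O[Si](C)(C)C(C)(C)C)c1)CC2=O)CO[Si](C(C)C)(C(C)C)C(C)C | intermediate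
27 | (2S)-2-(3,4-dihydroxyphenyl)-7-hydroxy-8-[(2Z)-4-hydroxy-3-methylbut-2-en-1-yl]-2,3-dihydro-4H-chromen-4-one | C/C(=C/Cc1c(O)ccc2c1O[C@H](c1ccc(O)c(O)c1)CC2=O)CO | target

**Step count**

Total step count: 16.
Longest linear sequence: 14 (steps 1–12, 15 and 16). Steps 13 and 14 form the side branch to 25.

**Steps most likely to fail**

Step 7 (ring-closing metathesis).
- What may go wrong: the catalyst may turn over slowly on the electron-poor 1,1-disubstituted alkene, the allyl double bond may migrate into conjugation before closure, or intermolecular metathesis may compete with ring closure.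
- Fallback: the Z alkene is built by a Z-selective phosphonate olefination instead of a tether. It sets out from 7. Silylation (TIPSCl, imidazole, DMF) should give the triisopropylsilyl ether F1. Lemieux–Johnson cleavage (OsO4 cat., NaIO4, 2,6-lutidine, dioxane–water) should give the arylacetaldehyde F2. Still–Gennari olefination with methyl 2-[bis(2,2,2-trifluoroethoxy)phosphoryl]propanoate (KN(SiMe3)2, 18-crown-6, THF, −78 °C) should give the Z-enoate F3. i-Bu2AlH (CH2Cl2, −78 °C) should give the Z-allylic alcohol F4. A second silylation with TIPSCl comes back to the route at 12.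

Step 15 (conjugate arylation).
- What may go wrong: protodeboronation of the electron-rich boronic acid, low electrophilicity of the 7-silyloxychromone, or poor facial selectivity with a para-oxygenated aryl group may limit the step.
- Fallback: O1–C2 is formed instead of C2–C1', and the configuration is secured by kinetic resolution. It sets out from 17. Double deprotonation (LiN(SiMe3)2, THF, −78 °C) and aldol addition to 3,4-bis(tert-butyldimethylsilyloxy)benzaldehyde should give the racemic β-hydroxy ketone F5. Intramolecular Mitsunobu etherification (PPh3, diisopropyl azodicarboxylate, THF, 0 °C) should give the racemic flavanone F6. Asymmetric transfer hydrogenation with Cp*RhCl[(R,R)-TsDPEN] (HCO2H–Et3N, EtOAc), stopped near half conversion, should reduce the 2R ketone to the cis-flavan-4-ol F7. The 2S ketone is left untouched; it is separated and is 26.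

Step 11 (MOM cleavage).
- What may go wrong: loss of the allylic silyl ether, or attack of the freed phenol on the allylic position, may accompany hydrolysis of the acetal.
- Fallback: this oxygen is unmasked before any silyl ether is present and carried through the metalation as a lithium phenoxide. It sets out from 10. CF3CO2H in CH2Cl2 at 0 °C, then water, should give the hydroxy lactone F8. i-Bu2AlH (CH2Cl2, −78 °C) should give the triol F9. TIPSCl (2 equiv) and imidazole should silylate the primary alcohol and the less hindered phenol but leave the hydroxyl flanked by bromine and the side chain, giving the bromophenol F10. n-BuLi (2.2 equiv, THF, −78 °C) should give the lithium 2-lithiophenoxide F11, and acylation with 13 comes back to the route at 17.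

**Further compounds**

F1 | step 7 | [2-allyl-4-bromo-3-(methoxymethoxy)phenoxy]triisopropylsilane | C=CCc1c(O[Si](C(C)C)(C(C)C)C(C)C)ccc(Br)c1OCOC
F2 | step 7 | 2-[3-bromo-2-(methoxymethoxy)-6-(triisopropylsilyloxy)phenyl]acetaldehyde | O=CCc1c(O[Si](C(C)C)(C(C)C)C(C)C)ccc(Br)c1OCOC
F3 | step 7 | methyl (2Z)-4-[3-bromo-2-(methoxymethoxy)-6-(triisopropylsilyloxy)phenyl]-2-methylbut-2-enoate | C/C(=C/Cc1c(O[Si](C(C)C)(C(C)C)C(C)C)ccc(Br)c1OCOC)C(=O)OC
F4 | step 7 | (2Z)-4-[3-bromo-2-(methoxymethoxy)-6-(triisopropylsilyloxy)phenyl]-2-methylbut-2-en-1-ol | C/C(=C/Cc1c(O[Si](C(C)C)(C(C)C)C(C)C)ccc(Br)c1OCOC)CO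
F5 | step 15 | racemic 3-[3,4-bis(tert-butyldimethylsilyloxy)phenyl]-3-hydroxy-1-{2-hydroxy-3-[(2Z)-3-methyl-4-(triisopropylsilyloxy)but-2-en-1-yl]-4-(triisopropylsilyloxy)phenyl}propan-1-one | C/C(=C/Cc1c(O[Si](C(C)C)(C(C)C)C(C)C)ccc(C(=O)CC(O)c2ccc(O[Si](C)(C)C(C)(C)C)c(O[Si](C)(C)C(C)(C)C)c2)c1O)CO[Si](C(C)C)(C(C)C)C(C)C
F6 | step 15 | racemic form of 26 | C/C(=C/Cc1c(O[Si](C(C)C)(C(C)C)C(C)C)ccc2c1OC(c1ccc(O[Si](C)(C)C(C)(C)C)c(O[Si](C)(C)C(C)(C)C)c1)CC2=O)CO[Si](C(C)C)(C(C)C)C(C)C
F7 | step 15 | (2R,4R)-2-[3,4-bis(tert-butyldimethylsilyloxy)phenyl]-8-[(2Z)-3-methyl-4-(triisopropylsilyloxy)but-2-en-1-yl]-7-(triisopropylsilyloxy)chroman-4-ol | C/C(=C/Cc1c(O[Si](C(C)C)(C(C)C)C(C)C)ccc2c1O[C@@H](c1ccc(O[Si](C)(C)C(C)(C)C)c(O[Si](C)(C)C(C)(C)C)c1)C[C@H]2O)CO[Si](C(C)C)(C(C)C)C(C)C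
F8 | step 11 | 7-bromo-6-hydroxy-3-methyl-1-benzoxepin-2(5H)-one | CC1=CCc2c(O)c(Br)ccc2OC1=O
F9 | step 11 | 4-bromo-2-[(2Z)-4-hydroxy-3-methylbut-2-en-1-yl]benzene-1,3-diol | C/C(=C/Cc1c(O)ccc(Br)c1O)CO
F10 | step 11 | 6-bromo-2-[(2Z)-3-methyl-4-(triisopropylsilyloxy)but-2-en-1-yl]-3-(triisopropylsilyloxy)phenol | C/C(=C/Cc1c(O[Si](C(C)C)(C(C)C)C(C)C)ccc(Br)c1O)CO[Si](C(C)C)(C(C)C)C(C)C
F11 | step 11 | lithium 6-lithio-2-[(2Z)-3-methyl-4-(triisopropylsilyloxy)but-2-en-1-yl]-3-(triisopropylsilyloxy)phenoxide | C/C(=C/Cc1c(O[Si](C(C)C)(C(C)C)C(C)C)ccc([Li])c1O[Li])CO[Si](C(C)C)(C(C)C)C(C)C
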